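**Plan**

- Retrosynthetic cuts: the primary acetate and the glycerol acetal; the ketone C(=O)–CH2 bond between the ring acyl carbon and the side chain; the ring CH2–CH2 bond C4–C5 of the cyclohexane (C1 = acyl-bearing quaternary carbon, C2 = CH, C3 = CMe2); then the C2–C3 and C1–C6 bonds, which leads back to (S)-carvone.
- Forward: carvone takes a 1,1-dimethylallyl group (future C3–C4) and an allyl group (future C6–C5) on adjacent carbons, its own six-membered ring serving as a temporary ring. The isopropenyl group is masked as an oxirane and the ring CH2 is hydroxylated. Metathesis/hydrogenation then closes the cyclohexane, and periodate excises the temporary ring (C=O to CO2H, oxirane to acetyl, surplus CH2 to formate). Acid chloride plus alkylzinc gives the diketone; acetal removal and lipase acetylation finish the route.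
- Enabling feature: the two olefin arms hang on the adjacent carbons C1 and C2, are flanked by the quaternary carbons C1 and C3, and are held trans-diequatorial by the temporary ring, so the 1,7-diene closes to the six-membered ring.
- Stereochemistry: C2 by addition anti to the isopropenyl group of carvone; C1 by allylation anti to the new group; the side-chain methyl from half-ester 14; the glycerol carbon from (S)-solketal 19.

Key step: step 3

Assumption: 8–11 are carried as mixtures of epimers at the carbinol carbon and the oxirane carbon; both centres vanish in step 4, so the mixture is not separated.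

**Route**

Step 1
Reactants: 1 (S)-(+)-carvone; 2 trimethyl(3-methylbut-2-en-1-yl)silane; 3 allyl bromide
Product: 6 (2R,3R,5S)-2-allyl-2-methyl-3-(2-methylbut-3-en-2-yl)-5-(prop-1-en-2-yl)cyclohexan-1-one, via silyl enol ether 4 (not isolated), via lithium enolate 5 (not isolated)
Conditions: 2 (1.5 equiv), Tf2NH (5 mol %, gives Me3SiNTf2 in the flask), CH2Cl2, −78 → −40 °C; evaporate; MeLi, THF, 0 °C; then 3, DMPU, −40 → 0 °C
Reagents that add atoms: none
Why: Hosomi–Sakurai conjugate allylation under silyl triflimide catalysis should transfer the silane through its CMe2 terminus to the β-carbon anti to the isopropenyl group (axial attack on the half-chair, which sets the ring CH stereocentre) and leave the enolate regiospecifically as its silyl ether, so that MeLi cleavage and allylation anti to the new bulky neighbour (regiospecific enolate alkylation) set the quaternary carbon trans to it.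

Step 2
Reactants: 6
Product: 9 (2R,3R,5S)-2-allyl-6-hydroxy-2-methyl-3-(2-methylbut-3-en-2-yl)-5-(2-methyloxiran-2-yl)cyclohexan-1-one, via silyl enol ether 7 (not isolated), via silyloxy ketone 8 (not isolated)
Conditions: Me3SiOTf, Et3N, CH2Cl2, 0 °C; pentane, filter; mCPBA (2.1 equiv), NaHCO3, CH2Cl2, −20 → 0 °C; aq. citric acid, THF, 0 °C
Reagents that add atoms: 3-chloroperoxybenzoic acid (mCPBA), O=C(OO)c1cccc(Cl)c1
Why: soft enolisation can only go toward the ring CH2 because the other α-carbon is quaternary, and the peracid should then react with the silyl enol ether (Rubottom oxidation) and with the 1,1-disubstituted isopropenyl group (Prilezhaev epoxidation) much faster than with the two monosubstituted olefins; the two new stereocentres form unselectively and are both erased in step 4.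

Step 3
Reactants: 9
Product: 11 (3S,4aR,8aR)-2-hydroxy-5,5,8a-trimethyl-3-(2-methyloxiran-2-yl)octahydronaphthalen-1(2H)-one, via hexahydronaphthalenone 10 (not isolated)
Conditions: second-generation Grubbs catalyst RuCl2(=CHPh)(PCy3)(H2IMes) (3 mol %), CH2Cl2 (5 mM), 40 °C; then solvent change to EtOAc, palladium on carbon (Pd/C, 10 wt %), H2 (1 atm), 23 °C
Reagents that add atoms: none
Why: Ring-closing olefin metathesis: the ruthenium benzylidene should initiate at the less hindered allyl terminus, the new alkylidene adds across the neopentyl-type vinyl group in a [2+2] step, and the ruthenacyclobutane collapses by retro-[2+2] to cyclohexene 10 and ethylene, whose loss drives the closure; hydrogenation over palladium in the same flask then saturates the new ring bond. The closest known reaction type is the ring-closing metathesis of 1,7-dienes with an allylic quaternary carbon to cyclohexenes, followed by catalytic hydrogenation. The ring closes as a six-membered carbocycle from a 1,7-diene and is trans-fused to the temporary cyclohexanone, because the allyl and 1,1-dimethylallyl arms stand trans-diequatorial on adjacent ring carbons. No stereocentre is formed: both ring-fusion centres come from step 1 and lie two and three bonds from the reacting carbons. The step needs chemoselectivity (only two of the original three olefins may react, and the ketol and oxirane must survive) and cyclisation over oligomerisation; the first is secured by the oxirane mask from step 2, the second by the two quaternary carbons flanking the tether and by high dilution.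

Step 4
Reactants: 11
Product: 13 (1R,2R)-1,3,3-trimethyl-2-(3-oxobutyl)cyclohexane-1-carboxylic acid, via formyl keto acid 12 (not isolated)
Conditions: H5IO6 (2.3 equiv), THF–H2O (3:1), 0 → 23 °C; then 1 M NaOH, 40 °C; acidify to pH 3
Reagents that add atoms: water, O
Why: Malaprade cleavage of the α-ketol should turn the ring carbonyl into the carboxylic acid and the carbinol carbon into an aldehyde, periodic acid opens and cleaves the oxirane to the methyl ketone, and hydroxide removes the formyl group of the resulting 2-formyl ketone by retro-Claisen cleavage, so the temporary ring is excised without touching either stereocentre.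

Step 5
Reactants: 14 monomethyl (R)-3-methylglutarate
Product: 16 (4R)-4-methyltetrahydro-2H-pyran-2-one, via hydroxy ester 15 (not isolated)
Conditions: BH3·SMe2, THF, 0 → 23 °C; MeOH; then TsOH (cat.), CH2Cl2, 23 °C
Reagents that add atoms: none
Why: borane should reduce the carboxylic acid chemoselectively beside the methyl ester, and the 5-hydroxy ester closes to the δ-lactone under acid catalysis (lactonisation), the stereocentre being remote from both events.

Step 6
Reactants: 16
Product: 18 (3S)-5-iodo-3-methylpentanoic acid, via silyl ester 17 (not isolated)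
Conditions: Me3SiI, CH2Cl2, 23 → 40 °C; then H2O
Reagents that add atoms: iodotrimethylsilane, C[Si](C)(C)I
Why: lactone cleavage with iodotrimethylsilane: silylation of the carbonyl oxygen and SN2 attack of iodide at the O–CH2 carbon should give the silyl ester of the ω-iodo acid, which water hydrolyses.

Step 7
Reactants: 18; 19 (S)-solketal
Product: 20 [(4R)-2,2-dimethyl-1,3-dioxolan-4-yl]methyl (3S)-5-iodo-3-methylpentanoate
Conditions: DCC, DMAP (cat.), CH2Cl2, 0 → 23 °C
Reagents that add atoms: none
Why: Steglich esterification should join the acid and the primary alcohol of the glycerol acetonide at low temperature, where neither the primary iodide nor the acetal reacts and the dioxolane stereocentre is untouched.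

Step 8
Reactants: 13; 20
Product: 23 [(4R)-2,2-dimethyl-1,3-dioxolan-4-yl]methyl (3R)-3-methyl-6-oxo-6-[(1R,2R)-1,3,3-trimethyl-2-(3-oxobutyl)cyclohexyl]hexanoate, via acid chloride 21 (not isolated), via alkylzinc iodide 22 (not isolated)
Conditions: 13: (COCl)2, DMF (cat.), CH2Cl2, 0 → 23 °C, evaporate; 20: zinc dust (activated with 1,2-dibromoethane/Me3SiCl), LiCl, THF, 35 °C; combine, Pd(PPh3)4 (5 mol %), THF, 0 → 23 °C
Reagents that add atoms: none
Why: Negishi acylation: the alkylzinc iodide made by zinc insertion should transfer its alkyl group to the acylpalladium species formed from the acid chloride and zerovalent palladium, and reductive elimination gives the ketone, organozinc halides being inert toward the ester, the acetal and the methyl ketone.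

Step 9
Reactants: 23
Product: 24 (2R)-2,3-dihydroxypropyl (3R)-3-methyl-6-oxo-6-[(1R,2R)-1,3,3-trimethyl-2-(3-oxobutyl)cyclohexyl]hexanoate
Conditions: AcOH–H2O (4:1), 40 °C
Reagents that add atoms: none
Why: acid hydrolysis of the isopropylidene acetal should free the diol, and the weak acid at moderate temperature should neither move the acyl group to the secondary oxygen nor start an aldol reaction of the 1,6-diketone.

Step 10
Reactants: 24; 25 vinyl acetate
Product: 26 (2R)-3-(acetyloxy)-2-hydroxypropyl (3R)-3-methyl-6-oxo-6-[(1R,2R)-1,3,3-trimethyl-2-(3-oxobutyl)cyclohexyl]hexanoate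
Conditions: immobilised Candida antarctica lipase B (Novozym 435), 25 (3 equiv), tert-butyl methyl ether, 25 °C
Reagents that add atoms: none
Why: lipase-catalysed transesterification with vinyl acetate as irreversible acyl donor should acetylate the primary hydroxyl of the 1-monoacylglycerol regioselectively under neutral conditions, the configuration of the glycerol carbon having been fixed by solketal.

**Compound list**

1 | (S)-(+)-carvone, (5S)-2-methyl-5-(prop-1-en-2-yl)cyclohex-2-en-1-one | CC1=CC[C@@H](CC1=O)C(C)=C | starting material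
2 | trimethyl(3-methylbut-2-en-1-yl)silane (prenyltrimethylsilane) | CC(C)=CC[Si](C)(C)C | starting material
3 | allyl bromide | C=CCBr | starting material
4 | trimethyl{[(3R,5S)-2-methyl-3-(2-methylbut-3-en-2-yl)-5-(prop-1-en-2-yl)cyclohex-1-en-1-yl]oxy}silane | C[Si](C)(C)OC1=C(C)[C@@H](C(C)(C)C=C)C[C@H](C(C)=C)C1 | intermediate
5 | lithium (3R,5S)-2-methyl-3-(2-methylbut-3-en-2-yl)-5-(prop-1-en-2-yl)cyclohex-1-en-1-olate | [Li]OC1=C(C)[C@@H](C(C)(C)C=C)C[C@H](C(C)=C)C1 | intermediate
6 | (2R,3R,5S)-2-allyl-2-methyl-3-(2-methylbut-3-en-2-yl)-5-(prop-1-en-2-yl)cyclohexan-1-one | O=C1C[C@@H](C(C)=C)C[C@H](C(C)(C)C=C)[C@@]1(C)CC=C | intermediate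
7 | trimethyl{[(3S,5R,6R)-6-allyl-6-methyl-5-(2-methylbut-3-en-2-yl)-3-(prop-1-en-2-yl)cyclohex-1-en-1-yl]oxy}silane | C[Si](C)(C)OC1=C[C@@H](C(C)=C)C[C@H](C(C)(C)C=C)[C@@]1(C)CC=C | intermediate
8 | (2R,3R,5S)-2-allyl-2-methyl-3-(2-methylbut-3-en-2-yl)-5-(2-methyloxiran-2-yl)-6-(trimethylsilyloxy)cyclohexan-1-one (epimers at C6 and at the oxirane carbon) | O=C1C(O[Si](C)(C)C)[C@@H](C2(C)CO2)C[C@H](C(C)(C)C=C)[C@@]1(C)CC=C | intermediate
9 | (2R,3R,5S)-2-allyl-6-hydroxy-2-methyl-3-(2-methylbut-3-en-2-yl)-5-(2-methyloxiran-2-yl)cyclohexan-1-one (same epimer mixture) | O=C1C(O)[C@@H](C2(C)CO2)C[C@H](C(C)(C)C=C)[C@@]1(C)CC=C | intermediate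
10 | (3S,4aR,8aR)-2-hydroxy-5,5,8a-trimethyl-3-(2-methyloxiran-2-yl)-3,4,4a,5,8,8a-hexahydronaphthalen-1(2H)-one | O=C1C(O)[C@@H](C2(C)CO2)C[C@@H]3C(C)(C)C=CC[C@@]13C | intermediate
11 | (3S,4aR,8aR)-2-hydroxy-5,5,8a-trimethyl-3-(2-methyloxiran-2-yl)octahydronaphthalen-1(2H)-one | O=C1C(O)[C@@H](C2(C)CO2)C[C@@H]3C(C)(C)CCC[C@@]13C | intermediate
12 | (1R,2R)-2-(2-formyl-3-oxobutyl)-1,3,3-trimethylcyclohexane-1-carboxylic acid (epimers at the formyl-bearing carbon) | CC(=O)C(C=O)C[C@@H]1C(C)(C)CCC[C@@]1(C)C(O)=O | intermediate
13 | (1R,2R)-1,3,3-trimethyl-2-(3-oxobutyl)cyclohexane-1-carboxylic acid | CC(=O)CC[C@@H]1C(C)(C)CCC[C@@]1(C)C(O)=O | intermediate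
14 | monomethyl (R)-3-methylglutarate, (3R)-5-methoxy-3-methyl-5-oxopentanoic acid | OC(=O)C[C@@H](C)CC(=O)OC | starting material
15 | methyl (3R)-5-hydroxy-3-methylpentanoate | OCC[C@@H](C)CC(=O)OC | intermediate
16 | (4R)-4-methyltetrahydro-2H-pyran-2-one | O=C1C[C@H](C)CCO1 | intermediate
17 | trimethylsilyl (3S)-5-iodo-3-methylpentanoate | ICC[C@@H](C)CC(=O)O[Si](C)(C)C | intermediate
18 | (3S)-5-iodo-3-methylpentanoic acid | ICC[C@@H](C)CC(O)=O | intermediate
19 | (S)-solketal, [(4S)-2,2-dimethyl-1,3-dioxolan-4-yl]methanol | OC[C@H]1COC(C)(C)O1 | starting material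
20 | [(4R)-2,2-dimethyl-1,3-dioxolan-4-yl]methyl (3S)-5-iodo-3-methylpentanoate | ICC[C@@H](C)CC(=O)OC[C@H]1COC(C)(C)O1 | intermediate
21 | (1R,2R)-1,3,3-trimethyl-2-(3-oxobutyl)cyclohexane-1-carbonyl chloride | CC(=O)CC[C@@H]1C(C)(C)CCC[C@@]1(C)C(Cl)=O | intermediate
22 | {(3S)-5-{[(4R)-2,2-dimethyl-1,3-dioxolan-4-yl]methoxy}-3-methyl-5-oxopentyl}(iodo)zinc | I[Zn]CC[C@@H](C)CC(=O)OC[C@H]1COC(C)(C)O1 | intermediate
23 | [(4R)-2,2-dimethyl-1,3-dioxolan-4-yl]methyl (3R)-3-methyl-6-oxo-6-[(1R,2R)-1,3,3-trimethyl-2-(3-oxobutyl)cyclohexyl]hexanoate | CC(=O)CC[C@@H]1C(C)(C)CCC[C@@]1(C)C(=O)CC[C@@H](C)CC(=O)OC[C@H]2COC(C)(C)O2 | intermediate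
24 | (2R)-2,3-dihydroxypropyl (3R)-3-methyl-6-oxo-6-[(1R,2R)-1,3,3-trimethyl-2-(3-oxobutyl)cyclohexyl]hexanoate | CC(=O)CC[C@@H]1C(C)(C)CCC[C@@]1(C)C(=O)CC[C@@H](C)CC(=O)OC[C@H](O)CO | intermediate
25 | vinyl acetate | CC(=O)OC=C | starting material
26 | (2R)-3-(acetyloxy)-2-hydroxypropyl (3R)-3-methyl-6-oxo-6-[(1R,2R)-1,3,3-trimethyl-2-(3-oxobutyl)cyclohexyl]hexanoate (CNP0140002.1) | CC(=O)CC[C@@H]1C(C)(C)CCC[C@@]1(C)C(=O)CC[C@@H](C)CC(=O)OC[C@H](O)COC(C)=O | target

**Step count and risks**

Total steps: 10. Longest linear sequence: 7 (steps 1, 2, 3, 4, 8, 9, 10); the side-chain branch is steps 5, 6, 7.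

Steps most likely to fail:

Step 4. The enolised 2-formyl ketone may be over-oxidised by periodate before it is deformylated (loss of the carbon next to the acetyl group), or the oxirane may open incompletely. The fallback sets out from 11 and comes back at 13. The carbinol of 11 would be oxidised with Dess–Martin periodinane in CH2Cl2 to the 1,2-dione F2. Periodic acid in aqueous THF should then cleave the dione to two carboxylic acids and the oxirane to the acetyl group, giving the β-keto diacid F3, which should lose CO2 on warming to about 50 °C and give 13. The surplus ring carbon then leaves as CO2 and no deformylation is needed.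

Step 1. The isopropenyl group may be lost to acid-induced cationic side reactions under the silyl triflimide catalyst, the addition at the hindered β-carbon may be sluggish, or proton exchange of the lithium enolate may spread the allylation to the CH2 side. The fallback sets out from 1 and comes back at 4. A Hosomi–Sakurai addition of 2 promoted by stoichiometric TiCl4 (CH2Cl2, −78 °C, aqueous work-up) should give the ketone F1 as a mixture of epimers at the methyl-bearing carbon. Thermodynamic enol silylation (Me3SiI, (Me3Si)2NH, CH2Cl2, −20 → 23 °C) should then give 4, which re-enters step 1 at the MeLi stage.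

Step 8. Acyl transfer at the neopentyl-type carbonyl may be slow, so that decarbonylation of the acylpalladium species or protonolysis of the zinc reagent takes over. The fallback sets out from 13 and 20 and comes back at 23. It is a nickel-catalysed reductive cross-electrophile coupling without a preformed organometallic: 13 would be activated in the flask with Boc2O and MgCl2 as the mixed anhydride F4 and coupled with iodide 20 (NiCl2(dme), 4,4'-di-tert-butyl-2,2'-bipyridine, zinc dust, N,N-dimethylacetamide, 25 °C). The bond should form by capture of the primary alkyl radical at an acylnickel species.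

Further compounds
F1 | step 1 | (3S,5S)-2-methyl-3-(2-methylbut-3-en-2-yl)-5-(prop-1-en-2-yl)cyclohexan-1-one (epimers at C2) | O=C1C[C@@H](C(C)=C)C[C@H](C(C)(C)C=C)C1C
F2 | step 4 | (4aR,8aR)-5,5,8a-trimethyl-3-(2-methyloxiran-2-yl)octahydronaphthalene-1,2-dione | O=C1C(=O)C(C2(C)CO2)C[C@@H]3C(C)(C)CCC[C@@]13C
F3 | step 4 | 2-acetyl-3-[(1R,2R)-2-carboxy-2,6,6-trimethylcyclohexyl]propanoic acid | CC(=O)C(C(O)=O)C[C@@H]1C(C)(C)CCC[C@@]1(C)C(O)=O
F4 | step 8 | tert-butyl carbonic (1R,2R)-1,3,3-trimethyl-2-(3-oxobutyl)cyclohexane-1-carboxylic anhydride | CC(=O)CC[C@@H]1C(C)(C)CCC[C@@]1(C)C(=O)OC(=O)OC(C)(C)C
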